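## Retrosynthetic overview
1. The last bond made is the C3–O ester. The oxidation-sensitive (Z)-2-methyl-3-(methylthio)acrylate goes on only after all oxygen chemistry is finished.
2. The 11-hydroxy-6,9-dien-8-one comes from isopetasol (7(11),9-dien-8-one) by a singlet-oxygen ene reaction, the likely natural origin of this pattern.
3. Isopetasol comes from 3,4-epoxyeudesm-7(11)-en-8-one: ionisation at C4, then the eudesmyl → eremophilenyl 1,2-H and 1,2-Me shifts, ended by loss of H-9.
4. The epoxide comes from eudesma-3,7(11)-dien-8-one, which comes from achiral germacrone by a catalyst-controlled, enantioselective transannular C5–C10 closure.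
5. Ring order: the ten-membered ring (nature's farnesyl C1–C10 closure) arrives with germacrone. Rings A and B are then made together in one step by the transannular bond, and no other ring is formed.

Assumption: germacrone, the crystalline main constituent of commercial zdravets oil and sold in bulk, counts as a cheap commercial starting material; eudesmane/eremophilane numbering is used (C3 carbinol, C4 CHMe, C5 quaternary, C8 ketone, C11 carbinol carbon).

## Route

Step 1
Reactants: 1 germacrone
Product: 2 (5R,10R)-eudesma-3,7(11)-dien-8-one (trans-decalin)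
Conditions: chiral IDPi Brønsted acid [N,N′-bis(triflyl)imidodiphosphorimidate built from two 3,3′-diaryl-BINOL units; the catalyst enantiomer that gives (5R,10R)] (5 mol %), CHCl3, 4 Å MS, −50 °C; minor 4(15)-ene isomer removed on AgNO3–silica
Reagents that add atoms: none
Why: Proposed new method: achiral acids already close germacrone to racemic trans-selinadienones, because protonation of the strained (E)-C1=C10 alkene at C1 places a C10 cation directly over C5 of the crossed chair–chair conformer; here a confined chiral acid, held by a hydrogen bond to the C8 ketone, protonates only one of the two rapidly interconverting planar-chiral conformers (dynamic kinetic resolution), anti addition across both alkenes sets C10 (R) and C5 (R) as a trans ring fusion, and the paired anion removes the axial H-3 from the C4 cation to give the endocyclic 3-ene; the closest known reaction types are the acid-catalysed germacrane → eudesmane transannular cyclisation and IDPi-catalysed enantioselective proton-initiated polyene cyclisation.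

Step 2
Reactants: 2 (5R,10R)-eudesma-3,7(11)-dien-8-one
Product: 3 (3R,4S,5R,10R)-3,4-epoxyeudesm-7(11)-en-8-one (oxygen on the face opposite the C10 methyl)
Conditions: mCPBA (1.05 equiv), CH2Cl2, −10 °C
Reagents that add atoms: mCPBA (3-chloroperoxybenzoic acid), O=C(OO)c1cccc(Cl)c1
Why: Prilezhaev epoxidation: the electron-rich trisubstituted C3=C4 alkene reacts far faster than the tetrasubstituted enone alkene, and the axial C10 methyl shields one face, so oxygen arrives from the other face and sets C3 (R) and C4 (S).

Step 3
Reactants: 3 (3R,4S,5R,10R)-3,4-epoxyeudesm-7(11)-en-8-one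
Product: 4 isopetasol, (3R,4R,5R)-3-hydroxyeremophila-7(11),9-dien-8-one
Conditions: Tf2NH (10 mol %), CH2Cl2–(CF3)2CHOH 4:1, 4 Å MS, −40 → 0 °C; aq NaHCO3 work-up; recrystallise to upgrade ee
Reagents that add atoms: none
Why: Proposed new method: the acid opens the epoxide at tertiary C4 through the Fürst–Plattner chair, which leaves O-3 axial and H-3 equatorial in the nodal plane of the empty orbital (so the usual Meinwald shift to a 3-ketone is stereoelectronically switched off) and leaves axial H-5 as the only aligned migrating group; a suprafacial 1,2-shift of H-5 on the face opposite the methyl sets C4 (R), a 1,2-shift of the C10 methyl on its own face sets C5 (R, methyls cis), the charge thereby moves away from the electron-withdrawing C3–O bond to C10, and loss of the ketone-acidified H-9 gives the cross-conjugated dienone as thermodynamic sink and returns the proton; the C3–O bond is never broken (C3 stays R, oxygen trans to the C4 methyl), while olefinic or 3,10-ether off-cycle products re-enter by reprotonation or retro-oxa-Michael opening; the closest known reaction types are the acid-induced C10→C5 methyl migration of 4,5-epoxyeudesmanes, the Westphalen rearrangement and the Lewis-acid-induced 1,2-H/1,2-Me shifts of drimanes to friedodrimanes.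

Step 4
Reactants: 4 isopetasol
Product: 6 (3R,4R,5R)-3,11-dihydroxyeremophila-6,9-dien-8-one, via 11-hydroperoxide 5 (not isolated)
Conditions: O2, 5,10,15,20-tetraphenylporphyrin (0.5 mol %), white LED, CH2Cl2, 0 °C; then PPh3 (1.1 equiv), 0 °C → rt
Reagents that add atoms: oxygen, O=O
Why: Schenck ene reaction: a fixed s-cis 7(11)-en-8-one reacts with singlet oxygen with geminal regioselectivity, so oxygen binds the β-carbon C11 and the axial H-6 on the carbon geminal to the carbonyl is removed from the face opposite the C5 methyl; the new C6=C7 bond stays conjugated, the s-trans C9=C10 enone is inert, no stereocentre is created, and PPh3 reduces the hydroperoxide in the same flask.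

Step 5
Reactants: 7 propargyl alcohol
Product: 9 (Z)-2-methyl-3-(methylthio)prop-2-en-1-ol, via vinylmagnesium chelate 8 (not isolated)
Conditions: MeMgBr (3 equiv), CuI (10 mol %), Et2O–THF, −10 °C → rt; then MeSSMe, 0 °C → rt; aq NH4Cl
Reagents that add atoms: methylmagnesium bromide, C[Mg]Br; dimethyl disulfide, CSSC
Why: Copper-catalysed, alkoxide-directed anti-carbomagnesiation of propargyl alcohol puts the methyl on C2 and magnesium on C3 cis to CH2O in a five-membered chelate, and sulfenylation of the vinyl–Mg bond with retention fixes sulfur cis to the carbinol carbon (Z).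

Step 6
Reactants: 9 (Z)-2-methyl-3-(methylthio)prop-2-en-1-ol
Product: 11 (Z)-2-methyl-3-(methylthio)prop-2-enoic acid, via Z-enal 10 (not isolated)
Conditions: MnO2, CH2Cl2, rt, filter, concentrate; then NaClO2, NaH2PO4, 2-methyl-2-butene, t-BuOH–H2O, 0 °C
Reagents that add atoms: sodium chlorite, [Na+].[O-]Cl=O
Why: MnO2 allylic oxidation followed by Pinnick oxidation: MnO2 tolerates sulfides, the sulfur of the push–pull enal is deactivated and HOCl is scavenged, and carrying the crude enal forward without chromatography avoids Z/E drift.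

Step 7
Reactants: 6 (3R,4R,5R)-3,11-dihydroxyeremophila-6,9-dien-8-one; 11 (Z)-2-methyl-3-(methylthio)prop-2-enoic acid
Product: 13 target CNP0150028.1, via mixed anhydride 12 (not isolated)
Conditions: 11, 2,4,6-Cl3C6H2COCl, Et3N, toluene, rt, filter; then 6, toluene, 75 °C
Reagents that add atoms: none
Why: DMAP-free Yamaguchi-type mixed-anhydride esterification, the protocol used for isomerisation-prone angelates: only the equatorial secondary C3–OH is acylated, the tertiary C11–OH (hydrogen-bonded to C8=O) is inert, no nucleophilic catalyst is present to scramble the Z alkene, and C3 keeps its configuration because its C–O bond is untouched.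

## Compound list
1 | germacrone, (3E,7E)-3,7-dimethyl-10-(propan-2-ylidene)cyclodeca-3,7-dien-1-one | C/C1=C\CC(=C(C)C)C(=O)C/C(C)=C/CC1 | starting material
2 | (5R,10R)-eudesma-3,7(11)-dien-8-one | CC1=CCC[C@]2(C)CC(=O)C(=C(C)C)C[C@@H]12 | intermediate
3 | (3R,4S,5R,10R)-3,4-epoxyeudesm-7(11)-en-8-one | C[C@@]12O[C@@H]1CC[C@]3(C)CC(=O)C(=C(C)C)C[C@@H]23 | intermediate
4 | isopetasol, (3R,4R,5R)-3-hydroxyeremophila-7(11),9-dien-8-one | O[C@@H]1CCC2=CC(=O)C(=C(C)C)C[C@]2(C)[C@H]1C | intermediate
5 | (3R,4R,5R)-11-hydroperoxy-3-hydroxyeremophila-6,9-dien-8-one | O[C@@H]1CCC2=CC(=O)C(C(C)(C)OO)=C[C@]2(C)[C@H]1C | intermediate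
6 | (3R,4R,5R)-3,11-dihydroxyeremophila-6,9-dien-8-one | O[C@@H]1CCC2=CC(=O)C(C(C)(C)O)=C[C@]2(C)[C@H]1C | intermediate
7 | propargyl alcohol (prop-2-yn-1-ol) | C#CCO | starting material
8 | (Z)-3-(bromomagnesio)-2-methylprop-2-en-1-olate bromomagnesium salt (chelate, drawn open) | Br[Mg]/C=C(/C)CO[Mg]Br | intermediate
9 | (Z)-2-methyl-3-(methylthio)prop-2-en-1-ol | CS/C=C(/C)CO | intermediate
10 | (Z)-2-methyl-3-(methylthio)prop-2-enal | CS/C=C(/C)C=O | intermediate
11 | (Z)-2-methyl-3-(methylthio)prop-2-enoic acid | CS/C=C(/C)C(=O)O | intermediate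
12 | (Z)-2-methyl-3-(methylthio)prop-2-enoic 2,4,6-trichlorobenzoic anhydride | CS/C=C(/C)C(=O)OC(=O)c1c(Cl)cc(Cl)cc1Cl | intermediate
13 | (3R,4R,5R)-11-hydroxy-8-oxoeremophila-6,9-dien-3-yl (Z)-2-methyl-3-(methylthio)prop-2-enoate | CS/C=C(/C)C(=O)O[C@@H]1CCC2=CC(=O)C(C(C)(C)O)=C[C@]2(C)[C@H]1C | target

## Step count and risks
Total steps: 7. Longest linear sequence: 5 (steps 1, 2, 3, 4, 7).

**Step 1** carries the risk of an unproven catalytic reaction, both in enantioselectivity and in 3-ene regioselectivity. The fallback sets out from 1 and returns at 4, and it replaces catalyst control by a late enzymatic resolution.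
- Compound 1 is cyclised with TsOH·H2O in CH2Cl2 to racemic eudesma-3,7(11)-dien-8-one F1.
- This is taken through the conditions of steps 2 and 3 as racemic 3,4-epoxyeudesm-7(11)-en-8-one F2 and racemic isopetasol F3.
- Immobilised Candida antarctica lipase B with vinyl butanoate in MTBE then acylates the (3R)-enantiomer. This follows the Kazlauskas rule for the trans-2-methylcyclohexanol pattern.
- The products are (3R,4R,5R)-isopetasol butanoate F4 and unreacted (3S,4S,5S)-isopetasol F5, which are separated by chromatography.
- K2CO3/MeOH on the ester gives 4.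

**Step 3** is the riskiest step. The hydride/methyl shift may lose to proton loss, giving allylic alcohols, or to ketone formation. The fallback sets out from 3 and returns at 4. It puts the leaving group anti-periplanar to H-5 and blocks O-3 as an ester.
- Catalytic HClO4 in THF–H2O opens 3 trans-diaxially to (3R,4R,5R,10R)-3,4-dihydroxyeudesm-7(11)-en-8-one F6.
- Ac2O/pyridine acetylates only the secondary hydroxyl, giving (3R,4R,5R,10R)-3-acetoxy-4-hydroxyeudesm-7(11)-en-8-one F7.
- Westphalen conditions (Ac2O, AcOH, catalytic H2SO4, rt) ionise the axial tertiary C4–O bond. That bond, H-5, the C10 methyl and the axial H-9 form one continuous anti-periplanar array, while the neighbouring acetoxy group suppresses pinacol and simple elimination pathways.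
- The product is (3R,4R,5R)-isopetasol acetate F8, and K2CO3/MeOH returns 4.

**Step 4** carries the risk of a slow ene reaction or of competing abstraction from the C12/C13 methyls. The fallback sets out from 4 and returns at 6, and it replaces the ene reaction by an ionic three-operation sequence.
- Alkaline H2O2 in MeOH (Weitz–Scheffer) attacks the less hindered β-carbon C11 and gives (3R,4R,5R,7S)-7,11-epoxy-3-hydroxyeremophil-9-en-8-one F9. It is drawn as one C7 epimer, and both epimers converge.
- SmI2 in THF–MeOH at −90 °C cleaves the C7–O bond to give the β-hydroxy ketone (3R,4R,5R,7S)-3,11-dihydroxyeremophil-9-en-8-one F10.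
- DDQ in refluxing dioxane dehydrogenates C6–C7 without touching the unactivated secondary alcohol, in the manner of the 4-en-3-one to 1,4-dien-3-one conversion, and gives 6.

## Further compounds
F1 | step 1 | racemic eudesma-3,7(11)-dien-8-one | CC1=CCC[C@]2(C)CC(=O)C(=C(C)C)C[C@@H]12.CC1=CCC[C@@]2(C)CC(=O)C(=C(C)C)C[C@H]12
F2 | step 1 | racemic 3,4-epoxyeudesm-7(11)-en-8-one | C[C@@]12O[C@@H]1CC[C@]3(C)CC(=O)C(=C(C)C)C[C@@H]23.C[C@]12O[C@H]1CC[C@@]3(C)CC(=O)C(=C(C)C)C[C@H]23
F3 | step 1 | racemic isopetasol | O[C@@H]1CCC2=CC(=O)C(=C(C)C)C[C@]2(C)[C@H]1C.O[C@H]1CCC2=CC(=O)C(=C(C)C)C[C@@]2(C)[C@@H]1C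
F4 | step 1 | (3R,4R,5R)-isopetasol butanoate | CCCC(=O)O[C@@H]1CCC2=CC(=O)C(=C(C)C)C[C@]2(C)[C@H]1C
F5 | step 1 | (3S,4S,5S)-isopetasol | O[C@H]1CCC2=CC(=O)C(=C(C)C)C[C@@]2(C)[C@@H]1C
F6 | step 3 | (3R,4R,5R,10R)-3,4-dihydroxyeudesm-7(11)-en-8-one | C[C@]1(O)[C@H](O)CC[C@]2(C)CC(=O)C(=C(C)C)C[C@@H]12
F7 | step 3 | (3R,4R,5R,10R)-3-acetoxy-4-hydroxyeudesm-7(11)-en-8-one | C[C@]1(O)[C@H](OC(C)=O)CC[C@]2(C)CC(=O)C(=C(C)C)C[C@@H]12
F8 | step 3 | (3R,4R,5R)-isopetasol acetate | CC(=O)O[C@@H]1CCC2=CC(=O)C(=C(C)C)C[C@]2(C)[C@H]1C
F9 | step 4 | (3R,4R,5R,7S)-7,11-epoxy-3-hydroxyeremophil-9-en-8-one | O[C@@H]1CCC2=CC(=O)[C@]3(OC3(C)C)C[C@]2(C)[C@H]1C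
F10 | step 4 | (3R,4R,5R,7S)-3,11-dihydroxyeremophil-9-en-8-one | O[C@@H]1CCC2=CC(=O)[C@H](C(C)(C)O)C[C@]2(C)[C@H]1C
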